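## The problem

Target 18, 8-(2,4-dihydroxy-6-pentylphenoxy)-6-hydroxy-3-pentyl-1H-isochromen-1-one, is an isocoumarin (benzo ring A fused to a 3-pentylpyranone) whose C8 oxygen bridges to C1′ of a second arene, ring B. This diaryl ether is the difficult bond: C8 lies next to C8a, which carries the lactone carbonyl C1, and C1′ lies between the C2′ hydroxyl and the C6′ pentyl chain, so three of the four positions ortho to the ether are substituted and a union of two finished arenes would be a hindered coupling. The molecule has no stereocentre and no configured double bond, so stereocentres created on the way need no control, only a later step that erases them. Two features fix the order of events: the enol lactone is opened by alkoxide or hydroxide and must be closed after all strongly basic steps, and ring B with free hydroxyls ortho and para to the ether oxygen is a very electron-rich, easily oxidised arene, so its phenols and the C6 phenol should stay masked until the end. Ring A has the pattern of an orsellinate (carboxyl carbon on C8a, methyl carbon on C4a, oxygens on C6 and C8) and can be bought; the pyranone then needs only C3 with its pentyl chain added to the benzylic carbon C4. The enabling feature is in ring B: the oxygens on C2′ and C4′ are meta to each other with unsubstituted C3′ between them, the pattern of an aromatised cyclohexane-1,3-dione, and the ether-bearing C1′ and pentyl-bearing C6′ are adjacent. Read as a 4-aryloxy-5-pentylcyclohexane-1,3-dione, ring B divides into an α-aryloxy enone (C3′, C2′, C1′, C6′) and a malonate (C5′, C4′), and the ether oxygen can be bound to C1′ before that carbon belongs to an arene.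

## Retrosynthesis

**18 ⇒ 17.** The three phenolic O–H groups are traced back to O-methyl ethers, giving isocoumarin 17. Methyl is chosen because one such ether arises anyway when ring A is differentiated and the two on ring B come from the aromatisation. A single global dealkylation then serves as the last step. It has to spare the diaryl ether, which has no sp3 carbon to attack, and the conjugated lactone.

**17 ⇒ 16 ⇒ 12 + 15.** The pyranone is opened at the lactone bond C1–O2 and then at C3–C4. This leads through keto ester 16 to toluate 12 and Weinreb amide 15, itself from acid chloride 13 and hydroxylamine salt 14. The alternative, alkynylation of a C4a halide followed by 6-endo cyclisation, would need a halogen that the orsellinate does not carry, whereas the C-methyl group of 12 is already the most acidic site. The forward steps are a lateral lithiation and acylation, then an enol lactonisation. Placing them late keeps the base-labile lactone out of the annulation.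

**12 ⇒ 10 ⇒ 8.** Ring B of 12 is taken back to the oxidation level of a cyclohexane-1,3-dione (10, by way of monomethyl ether 11) and then to its C5′ methoxycarbonyl derivative 8 (by way of acid 9). No skeletal bond is cut, but the arene becomes a 1,3-dicarbonyl compound that can be assembled by enolate chemistry. The forward direction asks for hydrolysis and decarboxylation, then a dehydrogenation that keeps the aryloxy group on C1′.

**8 ⇒ 6 + 7 (key disconnection).** Bonds C5′–C6′ and C3′–C4′ are cut, giving enone 6 and dimethyl malonate 7. The neighbouring cut, at C8–O or O–C1′ between two arenes, would require joining an ortho-substituted carbon with a di-ortho-substituted one. Here the ether is already present in 6 and ring B grows around it. The precursor 6 is acyclic in its ring B part and has no stereocentre. The forward reaction must add malonate in conjugate fashion and close the ring through the methyl ketone.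

**6 ⇒ 4 + 5; 4 ⇒ 2 + 3; 2 ⇒ 1.** The C1′=C6′ double bond is cut to phosphonate 4 and hexanal 5. The O–C1′ bond of 4 is cut to phenol 2 and diazo phosphonate 3. Phenol 2 comes from methyl orsellinate 1 by methylation of the non-chelated hydroxyl. The ether bond is thus made by carbenoid O–H insertion at an sp3 carbon, where ortho substitution on ring A matters little, and the phosphonate needed for the olefination arrives in the same step.

## Roads not taken

**Alternative 1:** The cut is at C4a–C4 and C8a–C1, the two carbon arms of the pyranone, which are traced to an aryne spanning C4a and C8a.
- **Forward step:** fluoride (CsF) unmasks the aryne from silylaryl triflate A2 and dimethyl malonate 7 inserts across it, the carbanion adding at C4a and the aryl anion at C8a taking an ester by acyl transfer, to give homophthalate A1.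
- **Merits:** both arms are set in one step. The C8 aryloxy group should direct the nucleophile to the distal aryne carbon, which is the required regiochemistry. Ring B is carried as a finished arene, so no decarboxylation or dehydrogenation is needed.
- **Weak points:** A2 already contains the hindered diaryl ether, so the hardest bond is only moved to an earlier copper-mediated coupling of an ortho-substituted ring A piece with a di-ortho-substituted ring B phenol. A2 also needs an ortho-silylation and triflation sequence on that elaborated ether. Malonates and arynes can give plain α-arylation beside insertion. A1 still needs C4 acylation, loss of the C4 ester and lactonisation to reach 17.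
- **Comparison:** after its key step this road is about as long as the chosen one and cleaner in oxidation-state terms. The chosen plan sets against it an ether bond made at an sp3 carbon and a commercial ring A that needs no aryne precursor.

**Alternative 2:** The cut is at C2′–C3′, C4′–C5′ and C1′–C2′ of ring B.
- **Forward step:** heating cyclobutenone A4 with ethoxyethyne A5 starts a Danheiser benzannulation (electrocyclic opening to a vinylketene, [2+2] addition to the alkyne, a second four-electron opening, six-electron closure, tautomerisation) that gives phenol A3.
- **Merits:** like the chosen plan it builds ring B on the ether oxygen, but ring B arrives aromatic, with C2′ as free hydroxyl and C4′ as ethyl ether, on a preformed isocoumarin. A3 is one dealkylation from 18, against six steps after the key step here. In convergency and in step count after ring formation this road is better.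
- **Weak points:** A4, a 4-aryloxycyclobutenone with a hydrogen on C4, has no dependable preparation; a ketene–alkyne cycloaddition of an aryloxyketene with an unactivated terminal alkyne is poor. The isocoumarin half of A4 must first be made with a free C8 hydroxyl. The enol lactone has to survive prolonged heating in the presence of ketenes.
- **Comparison:** the chosen plan cannot match the brevity after the key step. It offers instead a key step of a thoroughly known class, a precursor reached in three steps from a commercial ester, and commodity reagents for the aromatisation.

**Alternative 3:** The cut is at C6–C7, C8–C8a and C5–C6 of ring A.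
- **Forward step:** irradiation of diazo keto ester A7 gives, by Wolff rearrangement, an ester-substituted vinylketene that adds to aryl ethynyl ether A8; warming completes the ring opening and six-electron closure to benzoate A6.
- **Merits:** the ether oxygen enters on an sp carbon, so hindrance is again sidestepped. The polarity of the ynol ether fixes the regiochemistry of ring A. A6 is one O-methylation from compound 12 of the chosen route, reached without decarboxylation or dehydrogenation.
- **Weak points:** A8 needs the di-ortho-substituted ring B phenol, itself several steps from a commercial resorcinol ether, and then a two-step ethynylation of that hindered oxygen. Aryl ynol ethers are labile. The ketene from A7 is also an acylketene and may engage the electron-rich alkyne as a heterodiene to give a pyranone instead of the [2+2] adduct. A7 comes from a polymerisation-prone isopropenyl keto ester. Photochemistry limits scale.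
- **Comparison:** regiochemical certainty and direct arrival at an aromatic ring A are real advantages. Against them the chosen plan sets a purchased ring A, no photochemistry, and a ring B made from an aldehyde, a malonate and iodine. Once A7 and A8 are counted, this road is expected to be the longer one.

Key step: step 4

## Route

Assumption: 8, 9 and 10 are drawn as keto tautomers although they should exist largely as enols and as diastereomer mixtures, and the aromatisation in step 6 is taken to stop mainly at monomethyl ether 11; any regioisomeric monomethyl ether or dimethyl ether formed beside it converges on 12 in the methylation stage.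

Step 1
Reactants: 1 methyl 2,4-dihydroxy-6-methylbenzoate (methyl orsellinate)
Product: 2 methyl 2-hydroxy-4-methoxy-6-methylbenzoate
Conditions: MeI (1.05 equiv), K2CO3 (1.1 equiv), acetone, rt
Reagents that add atoms: iodomethane (CI)
Why: Williamson ether synthesis; the C2 hydroxyl is held in a hydrogen bond to the ester carbonyl and is the less acidic one, so one equivalent of MeI should alkylate only the hydroxyl para to the ester.

Step 2
Reactants: 2 methyl 2-hydroxy-4-methoxy-6-methylbenzoate; 3 dimethyl (1-diazo-2-oxopropyl)phosphonate
Product: 4 methyl 2-{[1-(dimethoxyphosphoryl)-2-oxopropyl]oxy}-4-methoxy-6-methylbenzoate (racemic)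
Conditions: Rh2(OAc)4 (2 mol %), PhMe, 80 °C, slow addition of 3
Reagents that add atoms: none
Why: Rhodium-carbenoid O–H insertion: loss of N2 from 3 gives an electrophilic carbenoid that the phenol oxygen captures (oxonium ylide, then 1,2-proton shift), so the hindered ether bond O–C1′ is formed at an sp3 carbon. The new stereocentre is racemic and is destroyed in step 3.

Step 3
Reactants: 4 methyl 2-{[1-(dimethoxyphosphoryl)-2-oxopropyl]oxy}-4-methoxy-6-methylbenzoate; 5 hexanal
Product: 6 methyl 4-methoxy-2-methyl-6-{[(3Z)-2-oxonon-3-en-3-yl]oxy}benzoate
Conditions: LiCl, DBU, MeCN, 0 °C to rt
Reagents that add atoms: none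
Why: Horner–Wadsworth–Emmons olefination under Masamune–Roush conditions, mild enough for an enolisable aldehyde; the lithium-chelated ketophosphonate anion adds to hexanal and loss of dimethyl phosphate gives the enone. The isomer with pentyl trans to acetyl (3Z) is expected to predominate, and the geometry is of no consequence because C1′ and C6′ later become arene carbons.

Step 4
Reactants: 6 methyl 4-methoxy-2-methyl-6-{[(3Z)-2-oxonon-3-en-3-yl]oxy}benzoate; 7 dimethyl malonate
Product: 8 methyl 2-{[5-(methoxycarbonyl)-2,4-dioxo-6-pentylcyclohexyl]oxy}-4-methoxy-6-methylbenzoate (diastereomer mixture)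
Conditions: NaOMe (1.2 equiv), 7 (1.3 equiv), MeOH, 65 °C; then aq. HCl, 0 °C
Reagents that add atoms: none
Why: Sodium dimethyl malonate adds to the β-carbon C6′ of the enone (Michael addition, bond C5′–C6′), proton exchange in methanol moves the enolate from C1′ to the methyl carbon C3′, and this enolate attacks a malonate ester carbonyl C4′ and expels methoxide (Claisen condensation, bond C3′–C4′). Ring B closes in a 6-exo-trig mode. The closest known reaction is the malonate annulation of alk-3-en-2-ones to 5-alkylcyclohexane-1,3-diones, the classical entry to 5-alkylresorcinols; here the enone carries an α-aryloxy group. The steps before the last are reversible and the sequence is pulled forward by deprotonation of the product to its β-diketonate. Stereocentres arise at C1′, C5′ and C6′ under equilibrating conditions as a mixture; none is controlled and none needs to be, since steps 5 and 6 remove all three. The step needs conjugate rather than carbonyl addition, which the soft stabilised nucleophile secures, and closure through C3′ rather than C1′: the C1′ enolate can reach a malonate ester only through a four-membered ring, and its 5-exo attack on the ring A ester is held back by the two ortho substituents that flank and twist that ester and by the quaternary centre it would create. The aryloxy group is never β to a carbanion, so it cannot be lost by elimination, and as an electron-rich aryloxide it is a poor leaving group for displacement by the malonate carbanion.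

Step 5
Reactants: 8 methyl 2-{[5-(methoxycarbonyl)-2,4-dioxo-6-pentylcyclohexyl]oxy}-4-methoxy-6-methylbenzoate
Product: 10 methyl 2-[(2,4-dioxo-6-pentylcyclohexyl)oxy]-4-methoxy-6-methylbenzoate, via keto acid 9 (not isolated)
Conditions: NaOH (aq. 1 M), MeOH, 50 °C; then HCl to pH 1, 65 °C
Reagents that add atoms: none
Why: Saponification of the aliphatic β-keto ester, which should be much faster than that of the ring A benzoate flanked by two ortho substituents, then decarboxylation of the β-keto acid on acidification through the usual six-membered transition state; the C5′ stereocentre is lost. Any ring A acid formed by over-hydrolysis would be re-esterified by MeI/K2CO3 in step 6.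

Step 6
Reactants: 10 methyl 2-[(2,4-dioxo-6-pentylcyclohexyl)oxy]-4-methoxy-6-methylbenzoate
Product: 12 methyl 2-(2,4-dimethoxy-6-pentylphenoxy)-4-methoxy-6-methylbenzoate, via monomethyl ether 11 (not isolated)
Conditions: I2 (2 equiv), MeOH, 65 °C; then MeI, K2CO3, acetone, 56 °C
Reagents that add atoms: methanol (CO); iodomethane (CI)
Why: Iodine–methanol oxidative aromatisation of a cyclohexane-1,3-dione: acid-catalysed formation of the vinylogous methyl ester, iodination of its dienol at C5′, loss of HI and tautomerisation should give the aryl ether and erase the stereocentres at C1′ and C6′. Williamson methylation of the crude phenol then converges all partly methylated products on 12.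

Step 7
Reactants: 13 hexanoyl chloride; 14 N,O-dimethylhydroxylamine hydrochloride
Product: 15 N-methoxy-N-methylhexanamide
Conditions: K2CO3, CH2Cl2/H2O, 0 °C to rt
Reagents that add atoms: none
Why: Schotten–Baumann acylation of the liberated hydroxylamine by the acid chloride gives the Weinreb amide.

Step 8
Reactants: 12 methyl 2-(2,4-dimethoxy-6-pentylphenoxy)-4-methoxy-6-methylbenzoate; 15 N-methoxy-N-methylhexanamide
Product: 16 methyl 2-(2,4-dimethoxy-6-pentylphenoxy)-4-methoxy-6-(2-oxoheptyl)benzoate
Conditions: LDA (1.2 equiv), THF, −78 °C; then 15, −78 to −40 °C; aq. NH4Cl
Reagents that add atoms: none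
Why: Lateral lithiation of an ortho-toluate: LDA removes a proton of the C-methyl group because the ortho ester stabilises the anion as an extended enolate, and acylation by the Weinreb amide forms C3–C4 and stops at the chelated tetrahedral intermediate, which releases the ketone only on quench, so double addition is excluded.

Step 9
Reactants: 16 methyl 2-(2,4-dimethoxy-6-pentylphenoxy)-4-methoxy-6-(2-oxoheptyl)benzoate
Product: 17 8-(2,4-dimethoxy-6-pentylphenoxy)-6-methoxy-3-pentyl-1H-isochromen-1-one
Conditions: p-TsOH·H2O (10 mol %), PhMe, 110 °C
Reagents that add atoms: none
Why: Acid-catalysed enol lactonisation: the enol oxygen of the benzylic ketone attacks the neighbouring ester carbonyl (6-exo-trig) and methanol is lost, driven by formation of the conjugated isocoumarin. Acid avoids the base-mediated Claisen closure through the other ketone α-carbon, which would lead to a naphthalenediol.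

Step 10
Reactants: 17 8-(2,4-dimethoxy-6-pentylphenoxy)-6-methoxy-3-pentyl-1H-isochromen-1-one
Product: 18 8-(2,4-dihydroxy-6-pentylphenoxy)-6-hydroxy-3-pentyl-1H-isochromen-1-one
Conditions: BBr3 (8 equiv), CH2Cl2, −78 °C to rt; then H2O
Reagents that add atoms: none
Why: BBr3 ether cleavage: each methoxy oxygen binds boron and bromide attacks the methyl carbon (SN2). The diaryl ether offers no sp3 carbon for this displacement and methoxyisocoumarins are routinely demethylated this way with the lactone intact, so hydrolysis of the aryl borates on work-up should give the triphenol.

## Compound list

1 | methyl 2,4-dihydroxy-6-methylbenzoate (methyl orsellinate) | COC(=O)c1c(C)cc(O)cc1O | starting material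
2 | methyl 2-hydroxy-4-methoxy-6-methylbenzoate | COC(=O)c1c(C)cc(OC)cc1O | intermediate
3 | dimethyl (1-diazo-2-oxopropyl)phosphonate | COP(=O)(OC)C(=[N+]=[N-])C(C)=O | starting material
4 | methyl 2-{[1-(dimethoxyphosphoryl)-2-oxopropyl]oxy}-4-methoxy-6-methylbenzoate (racemic) | COC(=O)c1c(C)cc(OC)cc1OC(C(C)=O)P(=O)(OC)OC | intermediate
5 | hexanal | CCCCCC=O | starting material
6 | methyl 4-methoxy-2-methyl-6-{[(3Z)-2-oxonon-3-en-3-yl]oxy}benzoate | CCCCC/C=C(\Oc1cc(OC)cc(C)c1C(=O)OC)C(C)=O | intermediate
7 | dimethyl malonate | COC(=O)CC(=O)OC | starting material
8 | methyl 2-{[5-(methoxycarbonyl)-2,4-dioxo-6-pentylcyclohexyl]oxy}-4-methoxy-6-methylbenzoate (diastereomer mixture) | CCCCCC1C(C(=O)OC)C(=O)CC(=O)C1Oc1cc(OC)cc(C)c1C(=O)OC | intermediate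
9 | 5-[5-methoxy-2-(methoxycarbonyl)-3-methylphenoxy]-2,4-dioxo-6-pentylcyclohexane-1-carboxylic acid (diastereomer mixture) | CCCCCC1C(C(=O)O)C(=O)CC(=O)C1Oc1cc(OC)cc(C)c1C(=O)OC | intermediate
10 | methyl 2-[(2,4-dioxo-6-pentylcyclohexyl)oxy]-4-methoxy-6-methylbenzoate (diastereomer mixture) | CCCCCC1CC(=O)CC(=O)C1Oc1cc(OC)cc(C)c1C(=O)OC | intermediate
11 | methyl 2-(2-hydroxy-4-methoxy-6-pentylphenoxy)-4-methoxy-6-methylbenzoate | CCCCCc1cc(OC)cc(O)c1Oc1cc(OC)cc(C)c1C(=O)OC | intermediate
12 | methyl 2-(2,4-dimethoxy-6-pentylphenoxy)-4-methoxy-6-methylbenzoate | CCCCCc1cc(OC)cc(OC)c1Oc1cc(OC)cc(C)c1C(=O)OC | intermediate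
13 | hexanoyl chloride | CCCCCC(=O)Cl | starting material
14 | N,O-dimethylhydroxylamine hydrochloride | CNOC.Cl | starting material
15 | N-methoxy-N-methylhexanamide | CCCCCC(=O)N(C)OC | intermediate
16 | methyl 2-(2,4-dimethoxy-6-pentylphenoxy)-4-methoxy-6-(2-oxoheptyl)benzoate | CCCCCC(=O)Cc1cc(OC)cc(Oc2c(OC)cc(OC)cc2CCCCC)c1C(=O)OC | intermediate
17 | 8-(2,4-dimethoxy-6-pentylphenoxy)-6-methoxy-3-pentyl-1H-isochromen-1-one | CCCCCc1cc2cc(OC)cc(Oc3c(OC)cc(OC)cc3CCCCC)c2c(=O)o1 | intermediate
18 | 8-(2,4-dihydroxy-6-pentylphenoxy)-6-hydroxy-3-pentyl-1H-isochromen-1-one | CCCCCc1cc2cc(O)cc(Oc3c(O)cc(O)cc3CCCCC)c2c(=O)o1 | target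

## Step count and least certain steps

Total step count: 10. Longest linear sequence: 9 steps (1 → 2 → 4 → 6 → 8 → 10 → 12 → 16 → 17 → 18); step 7 is a one-step side branch.

**Step 4 (key step).** Conjugate addition to a trisubstituted enone whose α-aryloxy group donates into the double bond may be slow and reversible. The C1′ enolate then persists long enough to attack the ring A ester (5-exo closure followed by loss of the acetyl group), or the malonate carbanion displaces the aryloxide from C1′ in a 3-exo closure. The fallback sets out from 6 and separates the two bond formations. A Mukaiyama–Michael addition of commercial tert-butyl[(1-methoxyethenyl)oxy]dimethylsilane to 6, promoted by TiCl4 in CH2Cl2 at −78 °C, forms C5′–C6′ without any basic enolate or malonate carbanion. After aqueous acid work-up it should give keto ester F1. A Dieckmann-type Claisen closure of F1 with KOtBu in THF at 0 °C then forms C3′–C4′ and delivers the dione directly. The fallback comes back to the route at 10 and makes step 5 unnecessary.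

**Step 2.** The phenol of 2 is chelated to the ester and electron-poor, so O–H insertion may be slow. Carbenoid dimerisation, insertion into adventitious water or attack on the electron-rich ring A could then take over. The fallback sets out from 2 and avoids the diazo compound. Commercial (E)-non-3-en-2-one is epoxidised with alkaline H2O2 (Weitz–Scheffer) to trans-epoxy ketone F2. The phenoxide of 2 (Cs2CO3, DMF, 70 °C) should open F2 at the carbonyl-activated α-carbon to give hydroxy ketone F3. F3 loses water under the same basic conditions, and the fallback comes back to the route at 6, bypassing 4.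

**Step 6.** The HI formed during aromatisation may cause loss of the aryloxy group next to the carbonyl (reductive cleavage by iodide, or elimination to the pentylresorcinol) or iodination of the electron-rich rings; dehydrogenation may also stall. The fallback sets out from 10 and uses a non-acidic dehydrogenation. Palladium-catalysed aerobic dehydrogenation (Pd(O2CCF3)2, 2-(dimethylamino)pyridine, TsOH, O2, DMSO, 80 °C) should give resorcinol F4. Double methylation of F4 with MeI and K2CO3 in acetone brings it back to the route at 12.

**Step 9.** The ester flanked by two ortho substituents is twisted out of the ring plane and may resist attack by the enol, so that loss of methanol stalls or prolonged heating in acid degrades the keto ester. The fallback sets out from 16. Saponification with KOH in aqueous ethanol at reflux should give keto acid F5. Cyclodehydration of F5 with acetic anhydride at 100 °C, by way of the mixed anhydride and O-acylation of the enol, brings it back to the route at 17.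

## Further compounds

F1 | step 4 | methyl 4-methoxy-2-[(6-methoxy-2,6-dioxo-4-pentylhexan-3-yl)oxy]-6-methylbenzoate (diastereomer mixture) | CCCCCC(CC(=O)OC)C(Oc1cc(OC)cc(C)c1C(=O)OC)C(C)=O
F2 | step 2 | trans-1-(3-pentyloxiran-2-yl)ethan-1-one (racemic, one enantiomer drawn) | CCCCC[C@H]1O[C@@H]1C(C)=O
F3 | step 2 | methyl 2-[(4-hydroxy-2-oxononan-3-yl)oxy]-4-methoxy-6-methylbenzoate (racemic, one enantiomer drawn) | CCCCC[C@@H](O)[C@@H](Oc1cc(OC)cc(C)c1C(=O)OC)C(C)=O
F4 | step 6 | methyl 2-(2,4-dihydroxy-6-pentylphenoxy)-4-methoxy-6-methylbenzoate | CCCCCc1cc(O)cc(O)c1Oc1cc(OC)cc(C)c1C(=O)OC
F5 | step 9 | 2-(2,4-dimethoxy-6-pentylphenoxy)-4-methoxy-6-(2-oxoheptyl)benzoic acid | CCCCCC(=O)Cc1cc(OC)cc(Oc2c(OC)cc(OC)cc2CCCCC)c1C(=O)O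
A1 | alternative 1 | methyl 2-(2,4-dimethoxy-6-pentylphenoxy)-4-methoxy-6-(2-methoxy-2-oxoethyl)benzoate | COC(=O)Cc1cc(OC)cc(Oc2c(OC)cc(OC)cc2CCCCC)c1C(=O)OC
A2 | alternative 1 | 3-(2,4-dimethoxy-6-pentylphenoxy)-5-methoxy-2-(trimethylsilyl)phenyl trifluoromethanesulfonate | COc1cc(OS(=O)(=O)C(F)(F)F)c([Si](C)(C)C)c(Oc2c(OC)cc(OC)cc2CCCCC)c1
A3 | alternative 2 | 8-(4-ethoxy-2-hydroxy-6-pentylphenoxy)-6-methoxy-3-pentyl-1H-isochromen-1-one | CCCCCc1cc(OCC)cc(O)c1Oc1cc(OC)cc2cc(CCCCC)oc(=O)c12
A4 | alternative 2 | 6-methoxy-8-[(4-oxo-2-pentylcyclobut-2-en-1-yl)oxy]-3-pentyl-1H-isochromen-1-one (racemic) | CCCCCC1=CC(=O)C1Oc1cc(OC)cc2cc(CCCCC)oc(=O)c12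
A5 | alternative 2 | ethoxyethyne | CCOC#C
A6 | alternative 3 | methyl 2-(2,4-dimethoxy-6-pentylphenoxy)-4-hydroxy-6-methylbenzoate | COC(=O)c1c(C)cc(O)cc1Oc1c(OC)cc(OC)cc1CCCCC
A7 | alternative 3 | methyl 2-diazo-4-methyl-3-oxopent-4-enoate | COC(=O)C(=[N+]=[N-])C(=O)C(C)=C
A8 | alternative 3 | 2-(ethynyloxy)-1,5-dimethoxy-3-pentylbenzene | C#COc1c(OC)cc(OC)cc1CCCCC
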